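The amounts are the same in every set-up, so what differs is the vessel and the way X and J are brought in.

| flask | X | J | remark | time |
|---|---|---|---|---|
| west | 0.17 M | 0.340 M | one stirred flow tank at steady state, fed with the mixture as stated, mean residence time 25 s |  |
| east | 0.17 M (fed, over 12.5 s) | 0.340 M | all but X at the start; X goes in evenly over 12.5 s, the run ends at 25 s | 25 s |
| south-east | 0.17 M | 0.340 M | a closed flask charged with all of it at once and left for 25 s | 25 s |
| north-east | 0.17 M | 0.340 M (fed, over 12.5 s) | all but J at the start; J goes in evenly over 12.5 s, the run ends at 25 s | 25 s |

    X + J → X.J (k1 = 0.22 M⁻¹ s⁻¹)
    J + X.J ⇌ J.X.J (K2 = 10 M⁻¹, k2 = 2.4 M⁻¹ s⁻¹)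
    X.J → D (k3 = 0.088 s⁻¹)
    J + D → J.D (k4 = 0.0068 M⁻¹ s⁻¹)

- the stated concentrations are those of everything mixed, before any reaction; amounts are the same in each set-up
- the feed brings no volume worth counting
- run time (east): 25 s

* the set-up with the highest amount of D at the outlet or at the end, in percent of the X put in ("none" if the first two lie within 2 percentage points) (west / east / south-east / north-east / none)
* amount of D at the outlet or at the end, in percent of the X put in, west
* amount of D at the outlet or at the end, in percent of the X put in, east
* amount of D at the outlet or at the end, in percent of the X put in, south-east
* amount of D at the outlet or at the end, in percent of the X put in, north-east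

Begin with south-east, where everything is present from the start. While J stands at its charge, X enters the bound forms in a pseudo-first-order way at 0.0748 s⁻¹, and X.J goes on to D at 0.088 s⁻¹. But J also takes X.J into J.X.J, with a forward half-life of 0.849 s, shorter than the 7.88 s of the step to D. So I treat that step as a pre-equilibrium. With J at its charge, this gives 3.40 for the parking ratio, which is J.X.J over X.J at equilibrium, the equilibrium constant 10 M⁻¹ times the concentration of J. The bound pool then leaks to D at 0.088 s⁻¹ divided by one plus that ratio, 0.0200 s⁻¹. I drop the loss of D to J.D, since its half-life of 5.0 min is longer than the 25 s run. The closed form for two first-order steps in series, entry then leak, gives 22.8% of D.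

The objection is that J does not stay at its charge. Each X that enters takes one J, and each J.X.J takes a second. On this first pass J would end near 0.115 M, so I redo the sum with the mean, 0.228 M. Entry slows to 0.0501 s⁻¹, but the leak rises to 0.0269 s⁻¹. The two changes pull against each other, and D comes to 22.9%. A doubt remains: one mean J stands in for a J that falls through the run, so this figure is rough. In east, the average X arrives at the mid-point of the feed and has 18.8 s, less than 25 s. The same formula with the same constants then gives 14.9%, so on this estimate south-east should give more D than east. West and north-east I leave unreckoned.

The forecast gives 22.8% for west, 18.4% for east, 27% for south-east and 20.2% for north-east, and it picks south-east: “Feeding delays reaction, so the all-at-once flask wins.”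

The simulation gives 22.8% for west, 18.8% for east, 27.3% for south-east and 20.0% for north-east, so south-east is highest.

At 25.0 s, south-east still has 50.6% of its J free, so the parking ratio has fallen from 3.40 to 1.72, and J.X.J over X.J reads 1.78. The parking step is a part of what holds D down in south-east, and it acts together with the short time: without that step south-east gives 52.7%, and left ten times as long it gives 81.6%. A flask like east but charged with 0.85 M of J still has 68.5% of it free at 25.0 s, so the ratio should be 5.83. It reads 5.80, and D stands at 15.8%, lower than east's 18.8%.

All constants were drawn at random within sensible limits; the run is a simulation.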